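**Retrosynthetic overview**

- The strategy rests on ring B (C1'–C6'), a 1,3,5-trisubstituted benzene with benzofuran C2 on C1', a free OH on C3' and OMe on C5'. This unsymmetrical resorcinol monomethyl ether is built last, so the two oxygens are different from the moment they appear.
- Ring B ⇒ 3-(benzofuran-2-yl)cyclobutenone 17 + methoxyacetylene 20 (C3'–C4' and C5'–C6' by ketene–alkyne [2+2], C2'–C3' by 6π closure); the C5 silyl ether is cleaved afterwards.
- 17 ⇒ 2-lithiobenzofuran + 3-ethoxycyclobutenone 14 (C2–C1' bond by 1,2-addition and hydrolytic transposition).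
- Furan ring ⇒ 2-ethynylphenol 12 (O1–C2 by cycloisomerisation) ⇒ salicylaldehyde 11 (C2 by one-carbon homologation, C3 by ortho-formylation).
- Ring A comes from vanillin: Dakin oxidation supplies O1 and directed metalation puts the prenyl group on C7. Ring order: A (given), then the furan ring, then B.

Key step: step 11

Remark: the target has no stereocentre and no stereogenic double bond, so there is no stereochemical task. Assumption: 3-ethoxycyclobut-2-en-1-one is taken as a purchased building block; methoxyacetylene is low-boiling and is made fresh (step 10).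

**Route**

Step 1
Reactants: 1 vanillin
Product: 2 3-methoxy-4-(triisopropylsilyloxy)benzaldehyde
Conditions: TIPSCl, imidazole, DMF, rt
Reagents that add atoms: triisopropylsilyl chloride, CC(C)[Si](Cl)(C(C)C)C(C)C
Why: Imidazole-mediated silylation of the only phenol; the bulky TIPS ether does not direct lithiation, resists n-BuLi and mild acid or base, and is removed by fluoride at the end.

Step 2
Reactants: 2 3-methoxy-4-(triisopropylsilyloxy)benzaldehyde
Product: 4 3-methoxy-4-(triisopropylsilyloxy)phenol, via aryl formate 3 (not isolated)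
Conditions: mCPBA, NaHCO3, CH2Cl2, 0 °C to rt; then Et3N (cat.), MeOH, rt
Reagents that add atoms: mCPBA, OOC(=O)c1cccc(Cl)c1
Why: Dakin-type Baeyer–Villiger oxidation in which the electron-rich aryl group migrates to give the aryl formate, followed by mild methanolysis of the formate that leaves the aryl silyl ether intact.

Step 3
Reactants: 4 3-methoxy-4-(triisopropylsilyloxy)phenol
Product: 5 2-methoxy-4-(methoxymethoxy)-1-(triisopropylsilyloxy)benzene
Conditions: MOMCl, iPr2NEt, CH2Cl2, 0 °C to rt
Reagents that add atoms: chloromethyl methyl ether, COCCl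
Why: O-alkylation of the phenol with MOMCl installs a chelating directing group for the ortho-lithiation that follows.

Step 4
Reactants: 5 2-methoxy-4-(methoxymethoxy)-1-(triisopropylsilyloxy)benzene; 6 prenyl bromide
Product: 8 2-methoxy-4-(methoxymethoxy)-3-(3-methylbut-2-enyl)-1-(triisopropylsilyloxy)benzene, via aryllithium 7 (not isolated)
Conditions: n-BuLi, TMEDA, THF, −20 to 0 °C; then CuBr·SMe2 (10 mol%), 6, −78 °C to rt
Reagents that add atoms: none
Why: Directed ortho-metalation occurs at the CH flanked by OMOM and OMe (cooperative coordination and inductive acidification, the bulky OTIPS group not directing), and copper-catalysed SN2 allylation of the aryllithium with the primary allylic bromide gives the linear prenyl arene.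

Step 5
Reactants: 8 2-methoxy-4-(methoxymethoxy)-3-(3-methylbut-2-enyl)-1-(triisopropylsilyloxy)benzene
Product: 9 3-methoxy-2-(3-methylbut-2-enyl)-4-(triisopropylsilyloxy)phenol
Conditions: HCl (ca. 1 M in MeOH), rt
Reagents that add atoms: none
Why: Acid-catalysed transacetalisation to methanol cleaves the MOM acetal under conditions too mild to hydrolyse the aryl TIPS ether or to cyclise the ortho-prenylphenol to a chroman.

Step 6
Reactants: 9 3-methoxy-2-(3-methylbut-2-enyl)-4-(triisopropylsilyloxy)phenol
Product: 11 2-hydroxy-4-methoxy-3-(3-methylbut-2-enyl)-5-(triisopropylsilyloxy)benzaldehyde, via salicyl alcohol 10 (not isolated)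
Conditions: MgCl2, Et3N, (CH2O)n, MeCN, reflux
Reagents that add atoms: paraformaldehyde (as formaldehyde), C=O
Why: Casnati–Skattebøl ortho-formylation, in which the magnesium phenoxide delivers formaldehyde to the only free ortho position and the benzylic alkoxide is oxidised by hydride transfer to a second formaldehyde.

Step 7
Reactants: 11 2-hydroxy-4-methoxy-3-(3-methylbut-2-enyl)-5-(triisopropylsilyloxy)benzaldehyde
Product: 12 2-ethynyl-5-methoxy-6-(3-methylbut-2-enyl)-4-(triisopropylsilyloxy)phenol
Conditions: dimethyl (1-diazo-2-oxopropyl)phosphonate, K2CO3 (excess), MeOH, 0 °C to rt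
Reagents that add atoms: dimethyl (1-diazo-2-oxopropyl)phosphonate, COP(=O)(OC)C(=[N+]=[N-])C(C)=O
Why: Seyferth–Gilbert homologation in its Ohira–Bestmann form converts the aldehyde into the terminal alkyne under carbonate conditions that tolerate a free phenol and the prenyl group.

Step 8
Reactants: 12 2-ethynyl-5-methoxy-6-(3-methylbut-2-enyl)-4-(triisopropylsilyloxy)phenol
Product: 13 6-methoxy-7-(3-methylbut-2-enyl)-5-(triisopropylsilyloxy)benzofuran
Conditions: [Rh(cod)Cl]2 (2.5 mol%), P(4-FC6H4)3 (10 mol%), DMF, 85 °C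
Reagents that add atoms: none
Why: Rhodium(I)-catalysed cycloisomerisation of a terminal 2-ethynylphenol through a rhodium vinylidene, whose α-carbon is attacked by the phenol oxygen (net 5-endo hydroalkoxylation), closes the furan ring with C2 and C3 unsubstituted.

Step 9
Reactants: 13 6-methoxy-7-(3-methylbut-2-enyl)-5-(triisopropylsilyloxy)benzofuran; 14 3-ethoxycyclobut-2-en-1-one
Product: 17 3-[6-methoxy-7-(3-methylbut-2-enyl)-5-(triisopropylsilyloxy)benzofuran-2-yl]cyclobut-2-en-1-one, via 2-lithiobenzofuran 15 (not isolated), via lithium cyclobutenolate 16 (not isolated)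
Conditions: n-BuLi, THF, −78 °C; then 14, −78 °C; then 1 M aq. HCl, 0 °C
Reagents that add atoms: water, O
Why: Benzofuran C2–H is the most acidic C–H and is lithiated cleanly, and 1,2-addition to the vinylogous ester followed by acid-induced ionisation, hydration at the ethoxy-bearing carbon and loss of ethanol is the standard route to 3-substituted cyclobutenones.

Step 10
Reactants: 18 chloroacetaldehyde dimethyl acetal
Product: 20 methoxyacetylene, via sodium methoxyacetylide 19 (not isolated)
Conditions: NaNH2 (3 equiv), liq. NH3, −33 °C; NH3 evaporated; then cold satd aq. NaCl, −70 to 0 °C; distilled into a −78 °C trap and kept as a cold toluene solution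
Reagents that add atoms: none
Why: Two amide-induced β-eliminations (methanol, then HCl) and deprotonation by the third equivalent give the sodium acetylide, which is protonated on aqueous quench and distilled off.

Step 11
Reactants: 17 3-[6-methoxy-7-(3-methylbut-2-enyl)-5-(triisopropylsilyloxy)benzofuran-2-yl]cyclobut-2-en-1-one; 20 methoxyacetylene
Product: 25 5-O-TIPS dinklagein A, via vinylketene 21 (not isolated), via vinylcyclobutenone 22 (not isolated), via dienylketene 23 (not isolated), via cyclohexadienone 24 (not isolated)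
Conditions: 20 (3 equiv), toluene, sealed tube, 80 °C
Reagents that add atoms: none
Why: Heating opens the cyclobutenone by 4π-electrocyclic cleavage to the vinylketene 21, whose electrophilic ketene carbon is attacked by the unsubstituted, nucleophilic carbon of the ynol ether, so that the [2+2] cycloaddition forms C3'–C4' and C5'–C6' and gives the 4-vinylcyclobutenone 22. A second 4π opening gives the dienylketene 23 (reversibly, so the geometry able to cyclise is drained), and thermal disrotatory 6π-electrocyclisation forms C2'–C3' and closes ring B as the cyclohexadienone 24, which tautomerises to the phenol. This is the Danheiser benzannulation of a 3-substituted cyclobutenone with an alkoxyacetylene, the known route to 5-substituted resorcinol monoethers. No stereocentre is formed. The selectivity needed is the regiochemistry of the [2+2] step, secured by the polarisation of the ynol ether against the ketene, which places OMe meta to the new OH and both meta to the benzofuranyl group; the prenyl olefin does not compete because the ynol ether is far more ketenophilic. The ketene carbonyl ends as the free C3'–OH and the methoxy-bearing alkyne carbon as C5', so no differentiation of two resorcinol oxygens is required.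

Step 12
Reactants: 25 5-O-TIPS dinklagein A
Product: 26 dinklagein A
Conditions: TBAF, AcOH, THF, 0 °C to rt
Reagents that add atoms: none
Why: Fluoride-induced desilylation (strong Si–F bond) frees the C5 phenol, acetic acid buffering the medium so the electron-rich bis-phenol is not exposed to base; the prenyl group and benzofuran are inert.

**Compound list**

1 | vanillin | COc1cc(C=O)ccc1O | starting material
2 | 3-methoxy-4-(triisopropylsilyloxy)benzaldehyde | COc1cc(C=O)ccc1O[Si](C(C)C)(C(C)C)C(C)C | intermediate
3 | 3-methoxy-4-(triisopropylsilyloxy)phenyl formate | COc1cc(OC=O)ccc1O[Si](C(C)C)(C(C)C)C(C)C | intermediate (not isolated)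
4 | 3-methoxy-4-(triisopropylsilyloxy)phenol | COc1cc(O)ccc1O[Si](C(C)C)(C(C)C)C(C)C | intermediate
5 | 2-methoxy-4-(methoxymethoxy)-1-(triisopropylsilyloxy)benzene | COCOc1ccc(O[Si](C(C)C)(C(C)C)C(C)C)c(OC)c1 | intermediate
6 | prenyl bromide (1-bromo-3-methylbut-2-ene) | CC(C)=CCBr | starting material
7 | [2-methoxy-6-(methoxymethoxy)-3-(triisopropylsilyloxy)phenyl]lithium | COCOc1ccc(O[Si](C(C)C)(C(C)C)C(C)C)c(OC)c1[Li] | intermediate (not isolated)
8 | 2-methoxy-4-(methoxymethoxy)-3-(3-methylbut-2-enyl)-1-(triisopropylsilyloxy)benzene | COCOc1ccc(O[Si](C(C)C)(C(C)C)C(C)C)c(OC)c1CC=C(C)C | intermediate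
9 | 3-methoxy-2-(3-methylbut-2-enyl)-4-(triisopropylsilyloxy)phenol | COc1c(O[Si](C(C)C)(C(C)C)C(C)C)ccc(O)c1CC=C(C)C | intermediate
10 | 2-(hydroxymethyl)-5-methoxy-6-(3-methylbut-2-enyl)-4-(triisopropylsilyloxy)phenol | COc1c(O[Si](C(C)C)(C(C)C)C(C)C)cc(CO)c(O)c1CC=C(C)C | intermediate (not isolated)
11 | 2-hydroxy-4-methoxy-3-(3-methylbut-2-enyl)-5-(triisopropylsilyloxy)benzaldehyde | COc1c(O[Si](C(C)C)(C(C)C)C(C)C)cc(C=O)c(O)c1CC=C(C)C | intermediate
12 | 2-ethynyl-5-methoxy-6-(3-methylbut-2-enyl)-4-(triisopropylsilyloxy)phenol | COc1c(O[Si](C(C)C)(C(C)C)C(C)C)cc(C#C)c(O)c1CC=C(C)C | intermediate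
13 | 6-methoxy-7-(3-methylbut-2-enyl)-5-(triisopropylsilyloxy)benzofuran | COc1c(O[Si](C(C)C)(C(C)C)C(C)C)cc2ccoc2c1CC=C(C)C | intermediate
14 | 3-ethoxycyclobut-2-en-1-one | CCOC1=CC(=O)C1 | starting material
15 | 2-lithio-6-methoxy-7-(3-methylbut-2-enyl)-5-(triisopropylsilyloxy)benzofuran | COc1c(O[Si](C(C)C)(C(C)C)C(C)C)cc2cc([Li])oc2c1CC=C(C)C | intermediate (not isolated)
16 | lithium 3-ethoxy-1-[6-methoxy-7-(3-methylbut-2-enyl)-5-(triisopropylsilyloxy)benzofuran-2-yl]cyclobut-2-en-1-olate (racemic) | CCOC1=CC(O[Li])(C1)c1cc2cc(O[Si](C(C)C)(C(C)C)C(C)C)c(OC)c(CC=C(C)C)c2o1 | intermediate (not isolated)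
17 | 3-[6-methoxy-7-(3-methylbut-2-enyl)-5-(triisopropylsilyloxy)benzofuran-2-yl]cyclobut-2-en-1-one | O=C1CC(=C1)c1cc2cc(O[Si](C(C)C)(C(C)C)C(C)C)c(OC)c(CC=C(C)C)c2o1 | intermediate
18 | chloroacetaldehyde dimethyl acetal (2-chloro-1,1-dimethoxyethane) | COC(OC)CCl | starting material
19 | sodium methoxyacetylide | [Na]C#COC | intermediate (not isolated)
20 | methoxyacetylene | C#COC | intermediate
21 | 3-[6-methoxy-7-(3-methylbut-2-enyl)-5-(triisopropylsilyloxy)benzofuran-2-yl]buta-1,3-dien-1-one (vinylketene) | O=C=CC(=C)c1cc2cc(O[Si](C(C)C)(C(C)C)C(C)C)c(OC)c(CC=C(C)C)c2o1 | intermediate (not isolated)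
22 | 3-methoxy-4-{1-[6-methoxy-7-(3-methylbut-2-enyl)-5-(triisopropylsilyloxy)benzofuran-2-yl]vinyl}cyclobut-2-en-1-one (racemic) | COC1=CC(=O)C1C(=C)c1cc2cc(O[Si](C(C)C)(C(C)C)C(C)C)c(OC)c(CC=C(C)C)c2o1 | intermediate (not isolated)
23 | 3-methoxy-5-[6-methoxy-7-(3-methylbut-2-enyl)-5-(triisopropylsilyloxy)benzofuran-2-yl]hexa-1,3,5-trien-1-one (dienylketene, ketene and vinyl groups cis on the central double bond) | O=C=C/C(OC)=C\C(=C)c1cc2cc(O[Si](C(C)C)(C(C)C)C(C)C)c(OC)c(CC=C(C)C)c2o1 | intermediate (not isolated)
24 | 3-methoxy-5-[6-methoxy-7-(3-methylbut-2-enyl)-5-(triisopropylsilyloxy)benzofuran-2-yl]cyclohexa-2,4-dien-1-one | O=C1CC(=CC(OC)=C1)c1cc2cc(O[Si](C(C)C)(C(C)C)C(C)C)c(OC)c(CC=C(C)C)c2o1 | intermediate (not isolated)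
25 | 5-O-TIPS dinklagein A, 3-methoxy-5-[6-methoxy-7-(3-methylbut-2-enyl)-5-(triisopropylsilyloxy)benzofuran-2-yl]phenol | COc1cc(O)cc(-c2cc3cc(O[Si](C(C)C)(C(C)C)C(C)C)c(OC)c(CC=C(C)C)c3o2)c1 | intermediate
26 | dinklagein A, 2-(3-hydroxy-5-methoxyphenyl)-6-methoxy-7-(3-methylbut-2-enyl)benzofuran-5-ol | COc1cc(O)cc(-c2cc3cc(O)c(OC)c(CC=C(C)C)c3o2)c1 | target

**Totals**

Total step count: 12. Longest linear sequence: 11 steps (steps 1–9, 11 and 12, from vanillin); step 10 is a one-step side branch.

**Steps most likely to fail**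

1. Step 11 (key benzannulation). The vinylketene may be intercepted by the newly formed phenol (aryl ester formation) or oligomerise, and the volatile ynol ether may polymerise before it is trapped; excess alkyne and a sealed vessel are the first countermeasures. Fallback: ring B is attached instead by cross-coupling. It sets out from benzofuran 13: C2-lithiation (n-BuLi, THF, −78 °C) and quench with 2-isopropoxy-4,4,5,5-tetramethyl-1,3,2-dioxaborolane should give the benzofuran-2-yl pinacol boronate F1. Suzuki–Miyaura coupling of F1 with purchased 3-bromo-5-methoxyphenol (Pd(dppf)Cl2, K3PO4, dioxane/H2O, 70 °C) comes back to the route at 25. Partial loss of the silyl ether under these conditions would be harmless, since step 12 removes it.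

2. Step 9 (cyclobutenone formation). Proton transfer from the acidic C4–H2 of the vinylogous ester to the heteroaryllithium may compete with 1,2-addition, and the strained enone may be cleaved during the acidic unmasking. Fallback: the cyclobutenone is given up as ketene source and vinylketene 21 is generated by photochemical Wolff rearrangement, the diazo-ketone form of the same benzannulation. It sets out from benzofuran 13. Lithiation to 15 and transmetalation with ZnCl2 give the benzofuran-2-ylzinc chloride F2. Negishi coupling of F2 with 3-bromobut-3-en-2-one (Pd(PPh3)4, THF, rt) gives the 3-(benzofuran-2-yl)but-3-en-2-one F3. Trifluoroacetylation of its kinetic enolate (LiHMDS, CF3CO2CH2CF3, THF, −78 °C) gives the trifluoromethyl 1,3-diketone F4. Detrifluoroacetylative diazo transfer (MsN3, Et3N, H2O, MeCN) gives the α-diazo ketone F5. Irradiation of F5 (300 nm, CH2Cl2, rt) with methoxyacetylene 20, then warming to 80 °C, passes through 21–24 and comes back to the route at 25.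

3. Step 7 (alkyne homologation). The aldehyde is deactivated as its phenoxide under the basic conditions, so homologation may be sluggish, and slow loss of the silyl ether in carbonate/methanol may accompany it. Fallback: the furan ring is closed by C–O coupling instead of cycloisomerisation, which also replaces step 8. It sets out from salicylaldehyde 11. Ramirez olefination (CBr4, PPh3, CH2Cl2, 0 °C) gives the 2-(2,2-dibromovinyl)phenol F6. Copper-catalysed intramolecular C–O coupling (CuI 5 mol%, K3PO4, THF, 80 °C) gives the 2-bromobenzofuran F7. Bromine–lithium exchange on F7 (n-BuLi, THF, −78 °C) comes back to the route at 15, which is carried on to 17 as in step 9.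

**Further compounds**

F1 | step 11 | 2-[6-methoxy-7-(3-methylbut-2-enyl)-5-(triisopropylsilyloxy)benzofuran-2-yl]-4,4,5,5-tetramethyl-1,3,2-dioxaborolane | COc1c(O[Si](C(C)C)(C(C)C)C(C)C)cc2cc(B3OC(C)(C)C(C)(C)O3)oc2c1CC=C(C)C
F2 | step 9 | [6-methoxy-7-(3-methylbut-2-enyl)-5-(triisopropylsilyloxy)benzofuran-2-yl]zinc chloride | COc1c(O[Si](C(C)C)(C(C)C)C(C)C)cc2cc([Zn]Cl)oc2c1CC=C(C)C
F3 | step 9 | 3-[6-methoxy-7-(3-methylbut-2-enyl)-5-(triisopropylsilyloxy)benzofuran-2-yl]but-3-en-2-one | CC(=O)C(=C)c1cc2cc(O[Si](C(C)C)(C(C)C)C(C)C)c(OC)c(CC=C(C)C)c2o1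
F4 | step 9 | 1,1,1-trifluoro-5-[6-methoxy-7-(3-methylbut-2-enyl)-5-(triisopropylsilyloxy)benzofuran-2-yl]hex-5-ene-2,4-dione | O=C(CC(=O)C(F)(F)F)C(=C)c1cc2cc(O[Si](C(C)C)(C(C)C)C(C)C)c(OC)c(CC=C(C)C)c2o1
F5 | step 9 | 1-diazo-3-[6-methoxy-7-(3-methylbut-2-enyl)-5-(triisopropylsilyloxy)benzofuran-2-yl]but-3-en-2-one | [N-]=[N+]=CC(=O)C(=C)c1cc2cc(O[Si](C(C)C)(C(C)C)C(C)C)c(OC)c(CC=C(C)C)c2o1
F6 | step 7 | 2-(2,2-dibromovinyl)-5-methoxy-6-(3-methylbut-2-enyl)-4-(triisopropylsilyloxy)phenol | COc1c(O[Si](C(C)C)(C(C)C)C(C)C)cc(C=C(Br)Br)c(O)c1CC=C(C)C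
F7 | step 7 | 2-bromo-6-methoxy-7-(3-methylbut-2-enyl)-5-(triisopropylsilyloxy)benzofuran | COc1c(O[Si](C(C)C)(C(C)C)C(C)C)cc2cc(Br)oc2c1CC=C(C)C
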